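## Structural features

Euchrenone a17 is a flavanone: benzo ring A is fused to the dihydropyranone ring C, and C2 of ring C carries aryl ring B, which is itself fused at C3'/C4' to a 2,2-dimethyl-dihydropyran (ring D). Ring A has a free hydroxyl at C7 and a prenyl chain at C8, the carbon between the ring oxygen O1 (on C8a) and the C7 oxygen; C5 and C6 are unsubstituted. The only stereocentre is C2 (S). It has no stereogenic neighbour, but it is benzylic to an electron-rich arene, bonded to O1 and beta to the C4 carbonyl, so it can be lost by reversible opening of ring C to the 2'-hydroxychalcone, most easily under base once the 7-hydroxyl is free. The fragile groups are the trisubstituted prenyl alkene (acid makes the adjacent 7-hydroxyl add across it; hydrogenation and electrophiles attack it), the beta-aryloxy ketone and the phenol para to the carbonyl. The difficulties are to set C2 in one absolute sense and keep it, to place the prenyl group on C8 and not C6, and to have one ortho-prenylphenol unit closed (ring D) while the other (C7-OH/C8-prenyl) stays open. The key step exploits the fact that O1 links C2 to the aromatic carbon C8a: if O1–C8a is the last bond of ring C to be made, a C2 carbinol of fixed configuration enters the ring with none of its four bonds touched.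

## Logic of the disconnections

**20 to 19.** The O–CH2 bond of the acetal on the C7 oxygen is added back (protecting-group cut). The free phenol of 20 would promote base-induced opening of ring C and would quench the bases and organometallics used earlier, so it stays masked to the end. The gain is an inert aryl ether that also directs the metalation. The forward step needs acid mild enough to leave the prenyl alkene unprotonated and C2 untouched.

**19 to 18 to 17.** C4 is taken back from carbonyl to carbinol (18) and then to its silyl ether (17). A C4 carbonyl beside a free C2 carbinol would be an aldol that can fragment or dehydrate, and it would compete in the reduction that sets C2. At the silyl ether level C4 is inert and its configuration is irrelevant. The forward steps must be fluoride desilylation and a non-acidic oxidation, because the C4 carbinol (para to the C7 oxygen, ortho to O1) ionises in acid.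

**17 to 16.** The O1–C8a bond is cut, opening ring C to an aryl bromide and a secondary benzylic carbinol. This is the one ring C bond whose formation does not involve C2, so configuration is transferred with retention by construction. The heterocycle is replaced by an open 1,3-dioxygenated three-carbon chain between two arenes. The forward step needs C–O reductive elimination at a doubly ortho-substituted carbon to outrun beta-hydride elimination, and the C4 oxygen must carry a group that cannot migrate to the neighbouring alkoxide.

**16 to 15.** The C–H bond at the carbinol carbon is cut, giving the aryl ketone. The stereocentre then comes from a prochiral carbonyl by catalyst-controlled hydride delivery. The gain is an achiral-at-C2 precursor. The catalyst must override the racemic silyloxy centre two atoms away and leave the alkene, aryl bromide and acetal alone.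

**15 to 14.** The O–Si bond is cut. Triisopropylsilyl is chosen over smaller silyl groups because it resists 1,5 O-to-O migration under carbonate base and loss in the formic acid medium. The forward silylation must be fast and cold enough to avoid dehydration of the aldol.

**14 to 8 and 12 (through 13).** The C3–C4 bond (flavonoid numbering) is cut by a retro-aldol, splitting the molecule into two arenes of similar size, each carrying one of the two difficult substitution patterns. The forward aldol needs a preformed kinetic enolate and low temperature so that neither retro-aldol nor dehydration to a chalcone intervenes.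

**8 to 3 and 4 (through 5, 6, 7), then 3 to 2 to 1.** The C8–CH2 bond is cut. The ring C–H between bromine and the acetal oxygen is the most acidic one, so deprotonation fixes the prenyl position, where electrophilic substitution would favour C6. The gain is a commercial bromophenol aldehyde plus two protecting operations. The forward step needs the aldehyde masked, an amide base (no bromine–lithium exchange), low temperature against aryne formation, and copper to favour SN2 over SN2' attack on 4.

**12 to 9 and 10 (through 11).** The aryl–CH2 bond and the O–C(CH3)2 bond of ring D are cut. The hydroxyl (ortho) and the acetyl group (meta) direct to the same carbon, and closing ring D at this stage removes the need to tell two ortho-prenylphenols apart later. The forward step needs an acid strong enough for a deactivated phenol without oligomerising the allyl cation.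

## Other disconnections considered

**Alternative 1:** The cut is at the two aryl–CH2 bonds (C8–CH2 and C3'–CH2). In the forward sense the bis(1,1-dimethylallyl) ether A2 would be heated so that two [3,3] shifts give the doubly C-prenylated flavanone A1.

- In its favour: both prenyl carbons would arrive in one metal-free operation on an intact flavanone, and each shift turns a reverse-prenyl ether into a normal prenyl group. On step economy for installing the prenyl carbons it is the better of the two plans.
- Against it here: the C7 ether can migrate to C6 as well as C8, so ring A regiochemistry is not guaranteed, whereas the chosen plan fixes C8 by directed metalation.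
- A1 contains two ortho-prenylphenols, and only the ring B one may be closed to ring D. Any selectivity would rest on the lower nucleophilicity of the C7 hydroxyl, which is a thin margin; the chosen plan closes ring D before ring A exists.
- The heat needed acts on a 7-hydroxyflavanone as it forms, which can open to the chalcone and lose C2.
- The disconnection says nothing about C2: A2 must already be a single enantiomer. Mechanistically the rearrangement is as reliable as any step in the chosen route; structurally it leaves the two hardest problems unsolved.

**Alternative 2:** The cut is at C4a–C5 inside ring A. Forward, acid would unmask the aldehyde of the polycarbonyl chain A4, the methylene between two carbonyls would condense on it, and dehydration and enolisation would give the chalcone A3.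

- In its favour: the prenyl position is written into the chain, so regiochemistry is as certain as in the chosen plan (equal on this point). The key step would lose only methanol and water and needs no halogen or precious metal, so it is better on atom economy.
- Against it here: A4 is a 1,3,5-tricarbonyl enone that would be laborious to assemble and can cyclise in other ways (O-cyclisation to pyranones, Michael addition to the enone).
- A3 is achiral, so C2 would still have to be set by an asymmetric oxa-Michael closure, which is reversible for simple 2'-hydroxychalcones and hard to control.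
- A chalcone like A3 is reachable far more simply by condensing two arenes, so building ring A de novo gains nothing in step count. The chosen plan is longer on paper than a chalcone route but sets C2 by a dependable ketone reduction and never passes through the chalcone equilibrium.

**Alternative 3:** The cut is at C3=C4 of an enol ether form of ring C. Forward, second-generation Grubbs catalyst would join the C2 vinyl group of A6 to its silyl enol ether to give the 2H-chromene A5; hydrolysis and a later Claisen shift to C8 would lead to 20.

- In its favour: the O1–C2 bond and the stereocentre could be made together by an enantioselective allylic etherification, and A5 is already at the ketone oxidation level, so no desilylation and oxidation at C4 would be needed. On oxidation-state economy it is the better plan; on reliance on one precious-metal ring closure the two are equal.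
- Against it here: the metathesis must engage a 1,1-disubstituted, electron-rich enol ether to make a trisubstituted alkene, which is slow.
- A6 carries a third terminal alkene in its 1,1-dimethylallyl ether that could enter the catalytic cycle.
- A5 could lose configuration at its doubly activated C2 by reversible electrocyclic opening of the pyran ring.
- The prenyl group would still arrive by a thermal shift with the C6/C8 question and the heating of a 7-hydroxyflavanone. The chosen plan is the safer one on C8 regiocontrol and on stereochemical integrity.

Key step: step 8

Assumption: the carbinol carbon created in the aldol step (C4 of the flavan) is carried as both epimers, since step 10 turns it into a carbonyl; names and SMILES of 14–18 leave it undefined.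

## Route

Step 1
Reactants: 1 2-bromo-4-hydroxybenzaldehyde
Product: 2 2-bromo-4-(methoxymethoxy)benzaldehyde
Conditions: MOMCl, iPr2NEt, CH2Cl2, 0 °C to rt
Reagents that add atoms: chloromethyl methyl ether, COCCl
Why: O-alkylation of the acidic para-formyl phenol with an alpha-chloro ether (Williamson-type etherification); the MOM ether later directs the ring metalation and withstands base, fluoride and palladium.

Step 2
Reactants: 2 2-bromo-4-(methoxymethoxy)benzaldehyde
Product: 3 2-bromo-1-(dimethoxymethyl)-4-(methoxymethoxy)benzene
Conditions: HC(OMe)3, MeOH, PPTS (cat.), rt; then Et3N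
Reagents that add atoms: trimethyl orthoformate, COC(OC)OC
Why: Acid-catalysed acetalisation driven by the orthoformate as water scavenger masks the aldehyde against the amide base and aryl-metal species of step 3; a catalytic pyridinium acid at room temperature is too weak to cleave the aryl MOM ether.

Step 3
Reactants: 3 2-bromo-1-(dimethoxymethyl)-4-(methoxymethoxy)benzene; 4 prenyl bromide (1-bromo-3-methylbut-2-ene)
Product: 8 2-bromo-4-(methoxymethoxy)-3-(3-methylbut-2-en-1-yl)benzaldehyde, via aryllithium 5 (not isolated), via arylcopper 6 (not isolated), via prenylated dimethyl acetal 7 (not isolated)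
Conditions: LiN(iPr)2 (LDA), THF, −78 °C; CuBr·SMe2, −78 to −40 °C; 4, −40 to 0 °C; then 1 M HCl, THF, rt
Reagents that add atoms: water, O
Why: Directed ortho-metalation removes the ring proton flanked by Br and OMOM, the most acidic one, and an amide base does not exchange the bromine. Transmetalation to monovalent copper suppresses LiBr loss to an aryne and steers the allylic substitution to the linear SN2 product. The dilute acid work-up hydrolyses the para-alkoxy-activated dimethyl acetal much faster than the aryl MOM ether.

Step 4
Reactants: 9 4-hydroxyacetophenone; 10 2-methylbut-3-en-2-ol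
Product: 12 6-acetyl-2,2-dimethylchroman [1-(2,2-dimethylchroman-6-yl)ethan-1-one], via 4-hydroxy-3-prenylacetophenone 11 (not isolated)
Conditions: Amberlyst 15, toluene, 80 °C, slow addition of 10
Reagents that add atoms: none
Why: Friedel–Crafts alkylation by the dimethylallyl cation at the only carbon that is ortho to OH and meta to acetyl, followed by acid-catalysed Markovnikov hydroalkoxylation of the prenyl alkene by the phenol, which closes ring D.

Step 5
Reactants: 12 6-acetyl-2,2-dimethylchroman; 8 2-bromo-4-(methoxymethoxy)-3-(3-methylbut-2-en-1-yl)benzaldehyde
Product: 14 3-[2-bromo-4-(methoxymethoxy)-3-(3-methylbut-2-en-1-yl)phenyl]-1-(2,2-dimethylchroman-6-yl)-3-hydroxypropan-1-one (racemic), via lithium enolate 13 (not isolated)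
Conditions: LiN(iPr)2 (LDA), THF, −78 °C; then 8, −78 °C; AcOH quench at −78 °C
Reagents that add atoms: none
Why: Directed aldol addition of a preformed kinetic lithium enolate to a non-enolisable aldehyde; the cold acidic quench prevents retro-aldol and dehydration to the chalcone, and the new carbinol centre is formed racemic, which does not matter.

Step 6
Reactants: 14 racemic aldol
Product: 15 3-[2-bromo-4-(methoxymethoxy)-3-(3-methylbut-2-en-1-yl)phenyl]-1-(2,2-dimethylchroman-6-yl)-3-[(triisopropylsilyl)oxy]propan-1-one (racemic)
Conditions: iPr3SiOTf, 2,6-lutidine, CH2Cl2, −40 to 0 °C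
Reagents that add atoms: triisopropylsilyl trifluoromethanesulfonate, CC(C)[Si](C(C)C)(C(C)C)OS(=O)(=O)C(F)(F)F
Why: O-silylation of a secondary alcohol with a silyl triflate and a hindered pyridine base; the bulky triisopropylsilyl ether blocks retro-aldol and elimination, tolerates the formic acid medium of step 7 and does not migrate to the neighbouring alkoxide in step 8.

Step 7
Reactants: 15 racemic silyloxy ketone
Product: 16 (1S)-3-[2-bromo-4-(methoxymethoxy)-3-(3-methylbut-2-en-1-yl)phenyl]-1-(2,2-dimethylchroman-6-yl)-3-[(triisopropylsilyl)oxy]propan-1-ol (both C3 epimers)
Conditions: RuCl[(S,S)-TsDPEN](p-cymene) (cat.), HCO2H/Et3N (5:2), CH2Cl2, rt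
Reagents that add atoms: none
Why: Noyori–Ikariya asymmetric transfer hydrogenation of an aryl alkyl ketone; the (S,S)-ligand delivers hydride to the Re face of the carbonyl through the outer-sphere Ru–H/N–H transition state, giving the (S)-carbinol under catalyst control for both C3 epimers. The alkene, aryl bromide and acetal are inert to the ruthenium hydride.

Step 8
Reactants: 16 (1S)-bromoaryl carbinol
Product: 17 (2S)-2-(2,2-dimethylchroman-6-yl)-7-(methoxymethoxy)-8-(3-methylbut-2-en-1-yl)-4-[(triisopropylsilyl)oxy]chroman (both C4 epimers)
Conditions: Pd(OAc)2 (cat.), 2-(di-tert-butylphosphino)-1,1'-binaphthyl (cat.), Cs2CO3, toluene, 70–80 °C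
Reagents that add atoms: none
Why: The phosphine reduces Pd(OAc)2 to a monoligated zerovalent palladium species that inserts into the C8a–Br bond; Cs2CO3 then deprotonates the palladium-bound carbinol, and the seven-membered aryl(alkoxo) chelate of divalent palladium releases the product by C–O reductive elimination. The closest known reaction type is the Buchwald–Hartwig-type intramolecular etherification of aryl bromides with secondary alcohols to 2-substituted chromans. Ring C closes in a 6-exo sense at the arene carbon, the six-membered ring arising by contraction of the seven-membered palladacycle. No stereocentre is created: C2 keeps the S configuration from step 7 because none of its bonds takes part, and C4 is a spectator in both epimeric forms. The selectivity needed is reductive elimination over beta-hydride elimination of the benzylic alkoxide; the bulky electron-rich biaryl phosphine and the two ortho substituents at C8a compress the Ar–Pd–O angle and speed reductive elimination. The silyl ether on the C4 oxygen cannot bind palladium or migrate, so only the six-membered closure is available. The prenyl alkene cannot reach the aryl–palladium bond without strain, and the MOM acetal is inert to carbonate.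

Step 9
Reactants: 17 silylated flavan
Product: 18 (2S)-2-(2,2-dimethylchroman-6-yl)-7-(methoxymethoxy)-8-(3-methylbut-2-en-1-yl)chroman-4-ol (both C4 epimers)
Conditions: Bu4NF, THF, 0 °C to rt; H2O
Reagents that add atoms: none
Why: Fluoride-induced desilylation driven by the Si–F bond; the basic, non-acidic medium leaves the MOM ether and alkene alone and avoids ionisation of the acid-sensitive C4 carbinol.

Step 10
Reactants: 18 flavan-4-ol
Product: 19 (2S)-2-(2,2-dimethylchroman-6-yl)-7-(methoxymethoxy)-8-(3-methylbut-2-en-1-yl)chroman-4-one
Conditions: Dess–Martin periodinane, NaHCO3, CH2Cl2, 0 °C to rt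
Reagents that add atoms: none
Why: Dess–Martin oxidation of a secondary benzylic alcohol under buffered, near-neutral conditions converges both C4 epimers on one ketone; C2 is beta to the new carbonyl and is not enolisable, and without base ring C does not open.

Step 11
Reactants: 19 MOM-protected flavanone
Product: 20 euchrenone a17 [(2S)-2-(2,2-dimethylchroman-6-yl)-7-hydroxy-8-(3-methylbut-2-en-1-yl)chroman-4-one]
Conditions: 2 M HCl, MeOH/THF, 40 °C
Reagents that add atoms: none
Why: Acid-catalysed cleavage of the aryl MOM acetal through an oxocarbenium ion trapped by methanol; dilute acid at modest temperature should leave the prenyl alkene unprotonated, and acidic conditions keep ring C closed so that C2 stays S.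

## Compound list

1 | 2-bromo-4-hydroxybenzaldehyde | O=Cc1ccc(O)cc1Br | starting material
2 | 2-bromo-4-(methoxymethoxy)benzaldehyde | COCOc1ccc(C=O)c(Br)c1 | intermediate
3 | 2-bromo-1-(dimethoxymethyl)-4-(methoxymethoxy)benzene | COCOc1ccc(C(OC)OC)c(Br)c1 | intermediate
4 | prenyl bromide (1-bromo-3-methylbut-2-ene) | CC(C)=CCBr | starting material
5 | [2-bromo-3-(dimethoxymethyl)-6-(methoxymethoxy)phenyl]lithium (not isolated) | [Li]c1c(OCOC)ccc(C(OC)OC)c1Br | intermediate
6 | [2-bromo-3-(dimethoxymethyl)-6-(methoxymethoxy)phenyl]copper (not isolated) | [Cu]c1c(OCOC)ccc(C(OC)OC)c1Br | intermediate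
7 | 2-bromo-1-(dimethoxymethyl)-4-(methoxymethoxy)-3-(3-methylbut-2-en-1-yl)benzene (not isolated) | CC(C)=CCc1c(OCOC)ccc(C(OC)OC)c1Br | intermediate
8 | 2-bromo-4-(methoxymethoxy)-3-(3-methylbut-2-en-1-yl)benzaldehyde | CC(C)=CCc1c(OCOC)ccc(C=O)c1Br | intermediate
9 | 4-hydroxyacetophenone | CC(=O)c1ccc(O)cc1 | starting material
10 | 2-methylbut-3-en-2-ol | C=CC(C)(C)O | starting material
11 | 4-hydroxy-3-(3-methylbut-2-en-1-yl)acetophenone (not isolated) | CC(=O)c1ccc(O)c(CC=C(C)C)c1 | intermediate
12 | 6-acetyl-2,2-dimethylchroman | CC(=O)c1ccc2c(c1)CCC(C)(C)O2 | intermediate
13 | lithium 1-(2,2-dimethylchroman-6-yl)ethen-1-olate (not isolated) | [Li]OC(=C)c1ccc2c(c1)CCC(C)(C)O2 | intermediate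
14 | 3-[2-bromo-4-(methoxymethoxy)-3-(3-methylbut-2-en-1-yl)phenyl]-1-(2,2-dimethylchroman-6-yl)-3-hydroxypropan-1-one (racemic) | CC(C)=CCc1c(OCOC)ccc(C(O)CC(=O)c2ccc3c(c2)CCC(C)(C)O3)c1Br | intermediate
15 | 3-[2-bromo-4-(methoxymethoxy)-3-(3-methylbut-2-en-1-yl)phenyl]-1-(2,2-dimethylchroman-6-yl)-3-[(triisopropylsilyl)oxy]propan-1-one (racemic) | CC(C)=CCc1c(OCOC)ccc(C(O[Si](C(C)C)(C(C)C)C(C)C)CC(=O)c2ccc3c(c2)CCC(C)(C)O3)c1Br | intermediate
16 | (1S)-3-[2-bromo-4-(methoxymethoxy)-3-(3-methylbut-2-en-1-yl)phenyl]-1-(2,2-dimethylchroman-6-yl)-3-[(triisopropylsilyl)oxy]propan-1-ol (both C3 epimers) | CC(C)=CCc1c(OCOC)ccc(C(O[Si](C(C)C)(C(C)C)C(C)C)C[C@H](O)c2ccc3c(c2)CCC(C)(C)O3)c1Br | intermediate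
17 | (2S)-2-(2,2-dimethylchroman-6-yl)-7-(methoxymethoxy)-8-(3-methylbut-2-en-1-yl)-4-[(triisopropylsilyl)oxy]chroman (both C4 epimers) | CC(C)=CCc1c(OCOC)ccc2c1O[C@H](c1ccc3c(c1)CCC(C)(C)O3)CC2O[Si](C(C)C)(C(C)C)C(C)C | intermediate
18 | (2S)-2-(2,2-dimethylchroman-6-yl)-7-(methoxymethoxy)-8-(3-methylbut-2-en-1-yl)chroman-4-ol (both C4 epimers) | CC(C)=CCc1c(OCOC)ccc2c1O[C@H](c1ccc3c(c1)CCC(C)(C)O3)CC2O | intermediate
19 | (2S)-2-(2,2-dimethylchroman-6-yl)-7-(methoxymethoxy)-8-(3-methylbut-2-en-1-yl)chroman-4-one | CC(C)=CCc1c(OCOC)ccc2c1O[C@H](c1ccc3c(c1)CCC(C)(C)O3)CC2=O | intermediate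
20 | euchrenone a17, (2S)-2-(2,2-dimethylchroman-6-yl)-7-hydroxy-8-(3-methylbut-2-en-1-yl)chroman-4-one | CC(C)=CCc1c(O)ccc2c1O[C@H](c1ccc3c(c1)CCC(C)(C)O3)CC2=O | target

## Step count and least certain steps

Total: 11 steps. Longest linear sequence: 10 steps (steps 1, 2, 3, 5, 6, 7, 8, 9, 10, 11, from 1 to 20); step 4 is a one-step side branch.

**Step 8 (key step).** The most likely failure is beta-hydride elimination of the benzylic palladium alkoxide outrunning C–O reductive elimination. That would return ketone 15 together with hydrodebrominated material. Oxidative addition at the doubly flanked C–Br bond may also be slow. The fallback closes the same O1–C2/C8a ether from the phenol side with inversion.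
- It sets out from 15, which would be reduced with RuCl[(R,R)-TsDPEN](p-cymene) and HCO2H/Et3N to the (1R)-bromoaryl carbinol F1.
- Miyaura borylation (B2pin2, Pd(OAc)2/SPhos, KOAc, dioxane, 80 °C; acetate is too weak to form the alkoxide) would give the (1R)-aryl pinacol boronate F2.
- Oxidation with NaBO3·4H2O in THF/H2O would give the (1R)-phenol carbinol F3.
- Mitsunobu cyclisation (PPh3, DIAD, THF, 0 °C) would displace the activated carbinol by the phenol with inversion, giving the (2S) ring. It comes back to the route at 17.

**Step 3.** The ortho-bromoaryllithium may lose LiBr to an aryne or let bromine migrate before it is trapped, and the allylic coupling may transpose to give the 1,1-dimethylallyl isomer. The fallback sets out from 3: the same deprotonation and copper transmetalation, but trapping at −78 °C with the more reactive and symmetrical allyl bromide, followed by the same acid work-up, would give 3-allyl-2-bromo-4-(methoxymethoxy)benzaldehyde F4. Olefin cross-metathesis of F4 with excess 2-methylbut-2-ene (second-generation Grubbs catalyst, CH2Cl2, 40 °C) would then give the prenyl group. It comes back at 8.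

**Step 4.** Ring alkylation of the acetyl-deactivated phenol may be sluggish, so that the allyl cation oligomerises, alkylates oxygen or adds twice. The fallback sets out from 9.
- O-alkylation with 3-chloro-3-methylbut-1-yne (K2CO3, KI, CuCl2 cat., acetone) would give 4-(2-methylbut-3-yn-2-yloxy)acetophenone F5.
- Heating in N,N-diethylaniline (propargyl Claisen rearrangement, hydrogen shift, electrocyclisation) would give 6-acetyl-2,2-dimethyl-2H-chromene F6.
- Hydrogenation of the chromene double bond (H2, Pd/C, EtOAc, 1 atm) comes back at 12.

**Step 7.** Facial selectivity may be poor for the C3 epimer whose silyloxy centre opposes the catalyst, and the amine may induce loss of silanol from the beta-silyloxy ketone. The fallback changes the reduction manifold: it sets out from 15 and uses Corey–Bakshi–Shibata reduction with (R)-2-methyl-CBS-oxazaborolidine and catecholborane in toluene at −78 °C. This is base-free, and catecholborane spares the trisubstituted alkene. It comes back at 16 and makes no new compound (F0).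

**Step 11.** The liberated 7-hydroxyl may add across the protonated prenyl alkene to form a second dimethylpyran ring, and C2 may partly epimerise through acid-promoted ring opening. The fallback avoids protic acid: it sets out from 19, where TMSOTf and 2,2'-bipyridyl in CH2Cl2 at 0 °C would exchange the MOM group for silicon to give the 7-trimethylsilyloxy flavanone F7. Hydrolysis of F7 with water during work-up comes back at 20.

## Further compounds

F1 | step 8 | (1R)-3-[2-bromo-4-(methoxymethoxy)-3-(3-methylbut-2-en-1-yl)phenyl]-1-(2,2-dimethylchroman-6-yl)-3-[(triisopropylsilyl)oxy]propan-1-ol | CC(C)=CCc1c(OCOC)ccc(C(O[Si](C(C)C)(C(C)C)C(C)C)C[C@@H](O)c2ccc3c(c2)CCC(C)(C)O3)c1Br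
F2 | step 8 | (1R)-1-(2,2-dimethylchroman-6-yl)-3-[4-(methoxymethoxy)-3-(3-methylbut-2-en-1-yl)-2-(4,4,5,5-tetramethyl-1,3,2-dioxaborolan-2-yl)phenyl]-3-[(triisopropylsilyl)oxy]propan-1-ol | CC(C)=CCc1c(OCOC)ccc(C(O[Si](C(C)C)(C(C)C)C(C)C)C[C@@H](O)c2ccc3c(c2)CCC(C)(C)O3)c1B1OC(C)(C)C(C)(C)O1
F3 | step 8 | (1R)-1-(2,2-dimethylchroman-6-yl)-3-[2-hydroxy-4-(methoxymethoxy)-3-(3-methylbut-2-en-1-yl)phenyl]-3-[(triisopropylsilyl)oxy]propan-1-ol | CC(C)=CCc1c(OCOC)ccc(C(O[Si](C(C)C)(C(C)C)C(C)C)C[C@@H](O)c2ccc3c(c2)CCC(C)(C)O3)c1O
F4 | step 3 | 3-allyl-2-bromo-4-(methoxymethoxy)benzaldehyde | C=CCc1c(OCOC)ccc(C=O)c1Br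
F5 | step 4 | 4-(2-methylbut-3-yn-2-yloxy)acetophenone | CC(=O)c1ccc(OC(C)(C)C#C)cc1
F6 | step 4 | 6-acetyl-2,2-dimethyl-2H-chromene | CC(=O)c1ccc2c(c1)C=CC(C)(C)O2
F0 | step 7 | none | none
F7 | step 11 | (2S)-2-(2,2-dimethylchroman-6-yl)-8-(3-methylbut-2-en-1-yl)-7-(trimethylsilyloxy)chroman-4-one | CC(C)=CCc1c(O[Si](C)(C)C)ccc2c1O[C@H](c1ccc3c(c1)CCC(C)(C)O3)CC2=O
A1 | alternative 1 | (S)-7-hydroxy-2-[4-hydroxy-3-(3-methylbut-2-en-1-yl)phenyl]-8-(3-methylbut-2-en-1-yl)chroman-4-one | CC(C)=CCc1c(O)ccc2c1O[C@H](c1ccc(O)c(CC=C(C)C)c1)CC2=O
A2 | alternative 1 | (S)-7-(2-methylbut-3-en-2-yloxy)-2-[4-(2-methylbut-3-en-2-yloxy)phenyl]chroman-4-one | C=CC(C)(C)Oc1ccc2c(c1)O[C@H](c1ccc(OC(C)(C)C=C)cc1)CC2=O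
A3 | alternative 2 | (E)-1-[2,4-dihydroxy-3-(3-methylbut-2-en-1-yl)phenyl]-3-(2,2-dimethylchroman-6-yl)prop-2-en-1-one | CC(C)=CCc1c(O)ccc(C(=O)/C=C/c2ccc3c(c2)CCC(C)(C)O3)c1O
A4 | alternative 2 | (E)-1-(2,2-dimethylchroman-6-yl)-9,9-dimethoxy-6-(3-methylbut-2-en-1-yl)non-1-ene-3,5,7-trione | COC(OC)CC(=O)C(CC=C(C)C)C(=O)CC(=O)/C=C/c1ccc2c(c1)CCC(C)(C)O2
A5 | alternative 3 | (S)-4-(tert-butyldimethylsilyloxy)-2-(2,2-dimethylchroman-6-yl)-7-(2-methylbut-3-en-2-yloxy)-2H-chromene | C=CC(C)(C)Oc1ccc2c(c1)O[C@H](c1ccc3c(c1)CCC(C)(C)O3)C=C2O[Si](C)(C)C(C)(C)C
A6 | alternative 3 | (S)-tert-butyl[(1-{2-[1-(2,2-dimethylchroman-6-yl)allyloxy]-4-(2-methylbut-3-en-2-yloxy)phenyl}vinyl)oxy]dimethylsilane | C=CC(C)(C)Oc1ccc(C(=C)O[Si](C)(C)C(C)(C)C)c(c1)O[C@H](c1ccc2c(c1)CCC(C)(C)O2)C=C
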